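**Retrosynthetic overview** (ring numbering of the target: O1, C2 aryl, C3 CH2OH, C4 carbinol side chain, C5 H2)
1. Target ⇐ dibenzyl ether 12 (hydrogenolysis) ⇐ vinyl tetrahydrofuran 10 (the C3 vinyl group is a masked CH2OH) ⇐ 1,4-diol 8 (O1–C5 ether closure) ⇐ γ-lactone 7 (C5 at the carboxyl level).
2. Key disconnection of 7: the C4–carbinol carbon bond (aldol) and the C3–vinyl bond (conjugate addition), made in one three-component operation from (R)-5-aryl butenolide 5, a vinyl copper reagent and aldehyde 1.
3. Enabling feature: the carbinol oxygen and ring oxygen O1 are 1,3-related through C4–C5. With C5 as a lactone C=O, C4 is an enolate carbon and C3 the β-carbon of a butenolide, so the C2 aryl group alone relays the all-trans C2/C3/C4 pattern and the carbinol configuration.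
4. Butenolide 5 ⇐ cis-semihydrogenation and lactonisation of propargylic alcohol 3 ⇐ asymmetric alkynylation of O-benzylvanillin 1 with methyl propiolate 2.
5. Ring order: there is only one ring. The O1–C2–C3–C4–C5 ring is made as the butenolide (step 2), kept through the key step, opened (step 4) and closed again at the ether level (step 5).

Key step: step 3

Remark on the chemistry: the ProPhenol enantiomer in step 1 is assumed to be chosen so that the (S)-carbinol results; both antipodes of the ligand are available, and the sense of induction would be checked on the first run.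

**Step 1**
Reactants: 1 4-(benzyloxy)-3-methoxybenzaldehyde; 2 methyl propiolate
Product: 3 methyl (S)-4-[4-(benzyloxy)-3-methoxyphenyl]-4-hydroxybut-2-ynoate
Conditions: Me2Zn (3 equiv), ProPhenol ligand (20 mol %, enantiomer chosen for the (S)-alcohol), Ph3PO (40 mol %), toluene, 4 °C; NH4Cl aq.
Reagents that add atoms: none
Why: Zinc–ProPhenol-catalysed asymmetric alkynylation of the non-enolisable aldehyde 1 with the zinc acetylide of 2 should set the benzylic stereocentre (the later ring carbon C2) by ligand control of the aldehyde face.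

**Step 2**
Reactants: 3 methyl (S)-4-[4-(benzyloxy)-3-methoxyphenyl]-4-hydroxybut-2-ynoate
Product: 5 (R)-5-[4-(benzyloxy)-3-methoxyphenyl]furan-2(5H)-one, via (Z)-hydroxy enoate 4 (not isolated)
Conditions: H2 (1 atm), Pd/CaCO3 poisoned with Pb(OAc)2 (Lindlar catalyst), quinoline, EtOAc, rt; then PPTS (cat.), CH2Cl2, rt
Reagents that add atoms: none
Why: Lindlar semihydrogenation should give the cis-enoate 4, whose hydroxyl then closes the butenolide by acid-catalysed lactonisation without touching the carbinol stereocentre (the descriptor changes from S to R only because the CIP ranking of the unsaturated carbon changes).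

**Step 3**
Reactants: 5 (R)-5-[4-(benzyloxy)-3-methoxyphenyl]furan-2(5H)-one; 1 4-(benzyloxy)-3-methoxybenzaldehyde
Product: 7 (3S,4R,5R)-5-[4-(benzyloxy)-3-methoxyphenyl]-3-{(R)-[4-(benzyloxy)-3-methoxyphenyl](hydroxy)methyl}-4-vinyldihydrofuran-2(3H)-one, via bromomagnesium enolate 6 (not isolated)
Conditions: CH2=CHMgBr (2.2 equiv), CuI (1.1 equiv), THF/Me2S, −40 °C, then 5, −78 °C; then 1 (1.3 equiv), −78 °C; AcOH in THF at −78 °C, then NH4Cl aq.
Reagents that add atoms: vinylmagnesium bromide, C=C[Mg]Br
Why: The divinylcuprate formed from CH2=CHMgBr and CuI should deliver a vinyl group to C4 of butenolide 5 (lactone numbering: O1, C2 carbonyl, C3, C4, C5 aryl) through a copper π-complex, oxidative addition and reductive elimination on the face opposite the C5 aryl group, and the resulting ring-locked (E)-enolate 6 is trapped in the same flask by aldehyde 1 through a closed, magnesium-chelated Zimmerman–Traxler chair on the face opposite the new vinyl group. The closest known reaction type is the three-component tandem organocopper conjugate addition/aldol trapping of cyclic enones and α,β-unsaturated lactones. No ring is closed; the step forms the C4–vinyl bond and the bond from lactone C3 (the later tetrahydrofuran C4) to the carbinol carbon, which completes the carbon skeleton. Three stereocentres arise: C4 is controlled by the C5 aryl group (trans), C3 by the C4 vinyl group (trans), and the carbinol carbon by the chair transition state, in which the enolate geometry forced by the ring and an equatorial aryl group lead to the anti aldol, that is the (R)-carbinol. The step needs 1,4-addition to win over 1,2-addition and over γ-deprotonation, which the soft cuprate at −78 °C should secure, and anti over syn selectivity, which the cyclic enolate geometry and a cold acidic quench (no retro-aldol equilibration) should secure.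

**Step 4**
Reactants: 7 (3S,4R,5R)-5-[4-(benzyloxy)-3-methoxyphenyl]-3-{(R)-[4-(benzyloxy)-3-methoxyphenyl](hydroxy)methyl}-4-vinyldihydrofuran-2(3H)-one
Product: 8 (1R,2R,3R,4R)-1,4-bis[4-(benzyloxy)-3-methoxyphenyl]-2-(hydroxymethyl)-3-vinylbutane-1,4-diol
Conditions: LiAlH4, THF, 0 °C (inverse addition); H2O/NaOH aq. work-up
Reagents that add atoms: none
Why: Hydride reduction of the lactone to the 1,4-diol (LiAlH4 ester reduction) should leave all four stereocentres untouched and expose the former carbonyl carbon as the only primary alcohol.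

**Step 5**
Reactants: 8 (1R,2R,3R,4R)-1,4-bis[4-(benzyloxy)-3-methoxyphenyl]-2-(hydroxymethyl)-3-vinylbutane-1,4-diol
Product: 10 (R)-[4-(benzyloxy)-3-methoxyphenyl]{(3R,4R,5R)-5-[4-(benzyloxy)-3-methoxyphenyl]-4-vinyltetrahydrofuran-3-yl}methanol, via primary monotosylate 9 (not isolated)
Conditions: TsCl (1.05 equiv), Et3N, DMAP (cat.), CH2Cl2, −10 → 0 °C; then KOt-Bu, THF, 0 °C → rt
Reagents that add atoms: p-toluenesulfonyl chloride, Cc1ccc(cc1)S(Cl)(=O)=O (its atoms are held only in intermediate 9)
Why: Selective sulfonylation of the sole primary hydroxyl followed by 5-exo-tet Williamson closure by the 1,4-related benzylic alkoxide (the 4-exo alternative from the other carbinol is far slower) should re-form the ring as the tetrahydrofuran with retention at the aryl-bearing carbon, because only the primary C–O bond is broken.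

**Step 6**
Reactants: 10 (R)-[4-(benzyloxy)-3-methoxyphenyl]{(3R,4R,5R)-5-[4-(benzyloxy)-3-methoxyphenyl]-4-vinyltetrahydrofuran-3-yl}methanol
Product: 12 (R)-[4-(benzyloxy)-3-methoxyphenyl]{(3R,4S,5R)-5-[4-(benzyloxy)-3-methoxyphenyl]-4-(hydroxymethyl)tetrahydrofuran-3-yl}methanol, via tetrahydrofuran-3-carbaldehyde 11 (not isolated)
Conditions: O3, CH2Cl2/MeOH, −78 °C (stopped at the first excess of ozone); then NaBH4, −78 → 0 °C
Reagents that add atoms: ozone, [O-][O+]=O
Why: Ozonolysis of the only alkene with reductive NaBH4 work-up should excise the terminal carbon and deliver the hydroxymethyl group, the aldehyde 11 being reduced before its α-centre (already in the favoured all-trans arrangement) can epimerise.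

**Step 7**
Reactants: 12 (R)-[4-(benzyloxy)-3-methoxyphenyl]{(3R,4S,5R)-5-[4-(benzyloxy)-3-methoxyphenyl]-4-(hydroxymethyl)tetrahydrofuran-3-yl}methanol
Product: 13 (R)-(4-hydroxy-3-methoxyphenyl)[(3R,4S,5R)-5-(4-hydroxy-3-methoxyphenyl)-4-(hydroxymethyl)tetrahydrofuran-3-yl]methanol
Conditions: H2 (1 atm), 10% Pd/C, EtOAc/EtOH, rt, stopped at complete debenzylation
Reagents that add atoms: none
Why: Hydrogenolysis of the two aryl benzyl ethers over Pd/C under neutral conditions should be much faster than cleavage of the benzylic alcohol or of the benzylic ring C–O bond, so the bisphenol should be released without stereochemical change.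

**Compound list**
1 | 4-(benzyloxy)-3-methoxybenzaldehyde | COc1cc(C=O)ccc1OCc1ccccc1 | starting material
2 | methyl propiolate | C#CC(=O)OC | starting material
3 | methyl (S)-4-[4-(benzyloxy)-3-methoxyphenyl]-4-hydroxybut-2-ynoate | O[C@@H](c1ccc(OCc2ccccc2)c(OC)c1)C#CC(=O)OC | intermediate
4 | methyl (R,Z)-4-[4-(benzyloxy)-3-methoxyphenyl]-4-hydroxybut-2-enoate (not isolated) | O[C@@H](c1ccc(OCc2ccccc2)c(OC)c1)/C=C\C(=O)OC | intermediate
5 | (R)-5-[4-(benzyloxy)-3-methoxyphenyl]furan-2(5H)-one | O=C1O[C@@H](c2ccc(OCc3ccccc3)c(OC)c2)C=C1 | intermediate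
6 | bromomagnesium enolate of (5R)-trans-5-[4-(benzyloxy)-3-methoxyphenyl]-4-vinyldihydrofuran-2(3H)-one (not isolated) | Br[Mg]OC1=C[C@@H](C=C)[C@H](c2ccc(OCc3ccccc3)c(OC)c2)O1 | intermediate
7 | (3S,4R,5R)-5-[4-(benzyloxy)-3-methoxyphenyl]-3-{(R)-[4-(benzyloxy)-3-methoxyphenyl](hydroxy)methyl}-4-vinyldihydrofuran-2(3H)-one | COc1cc([C@H](O)[C@H]2C(=O)O[C@@H](c3ccc(OCc4ccccc4)c(OC)c3)[C@@H]2C=C)ccc1OCc1ccccc1 | intermediate
8 | (1R,2R,3R,4R)-1,4-bis[4-(benzyloxy)-3-methoxyphenyl]-2-(hydroxymethyl)-3-vinylbutane-1,4-diol (C1 is the carbinol carbon next to the hydroxymethyl-bearing carbon) | COc1cc([C@H](O)[C@@H](CO)[C@@H](C=C)[C@@H](O)c2ccc(OCc3ccccc3)c(OC)c2)ccc1OCc1ccccc1 | intermediate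
9 | primary mono-p-toluenesulfonate of 8 (not isolated) | COc1cc([C@H](O)[C@@H](COS(=O)(=O)c2ccc(C)cc2)[C@@H](C=C)[C@@H](O)c2ccc(OCc3ccccc3)c(OC)c2)ccc1OCc1ccccc1 | intermediate
10 | (R)-[4-(benzyloxy)-3-methoxyphenyl]{(3R,4R,5R)-5-[4-(benzyloxy)-3-methoxyphenyl]-4-vinyltetrahydrofuran-3-yl}methanol | COc1cc([C@H](O)[C@H]2CO[C@@H](c3ccc(OCc4ccccc4)c(OC)c3)[C@@H]2C=C)ccc1OCc1ccccc1 | intermediate
11 | (2R,3R,4R)-2-[4-(benzyloxy)-3-methoxyphenyl]-4-{(R)-[4-(benzyloxy)-3-methoxyphenyl](hydroxy)methyl}tetrahydrofuran-3-carbaldehyde (not isolated) | COc1cc([C@H](O)[C@H]2CO[C@@H](c3ccc(OCc4ccccc4)c(OC)c3)[C@@H]2C=O)ccc1OCc1ccccc1 | intermediate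
12 | (R)-[4-(benzyloxy)-3-methoxyphenyl]{(3R,4S,5R)-5-[4-(benzyloxy)-3-methoxyphenyl]-4-(hydroxymethyl)tetrahydrofuran-3-yl}methanol | COc1cc([C@H](O)[C@H]2CO[C@@H](c3ccc(OCc4ccccc4)c(OC)c3)[C@@H]2CO)ccc1OCc1ccccc1 | intermediate
13 | (R)-(4-hydroxy-3-methoxyphenyl)[(3R,4S,5R)-5-(4-hydroxy-3-methoxyphenyl)-4-(hydroxymethyl)tetrahydrofuran-3-yl]methanol | COc1cc([C@H](O)[C@H]2CO[C@@H](c3ccc(O)c(OC)c3)[C@@H]2CO)ccc1O | target

**Step count:** 7 steps in total; longest linear sequence 7 steps (1 → 3 → 5 → 7 → 8 → 10 → 12 → 13).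

**Steps most likely to fail**

- **Step 3.** The aldol trapping may lose anti/syn selectivity at the carbinol carbon (open transition state, or retro-aldol equilibration of the magnesium aldolate). The basic organometallic may also deprotonate the γ-position of 5 in competition with conjugate addition. Fallback: the route sets out from 7 obtained as a mixture of carbinol epimers. Oxidation with Dess–Martin periodinane (CH2Cl2, rt) should give the β-keto lactone (3S,4R,5R)-3-[4-(benzyloxy)-3-methoxybenzoyl]-5-[4-(benzyloxy)-3-methoxyphenyl]-4-vinyldihydrofuran-2(3H)-one F1, whose acidic C3 stays trans to the vinyl group. Catalyst-controlled transfer hydrogenation of the aryl ketone with RuCl[(R,R)-TsDPEN](p-cymene) and HCO2H/Et3N (the enantiomer predicted by the acetophenone model for the (R)-carbinol) should then come back to 7 as a single carbinol epimer.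

- **Step 1.** The electron-rich, weakly electrophilic aldehyde may react sluggishly and with insufficient enantioselectivity, and the propiolate may oligomerise. Fallback: from 1 and 2, addition of the lithium acetylide of 2 (LiN(SiMe3)2, THF, −78 °C) should give racemic methyl 4-[4-(benzyloxy)-3-methoxyphenyl]-4-hydroxybut-2-ynoate F2. Oxidation with MnO2 (CH2Cl2, rt) should give the ynone methyl 4-[4-(benzyloxy)-3-methoxyphenyl]-4-oxobut-2-ynoate F3. Oxazaborolidine-catalysed reduction (2-methyl-CBS-oxazaborolidine, catecholborane, −78 °C; the catalyst enantiomer that delivers the (S)-carbinol with aryl as the large group, predicted to be (S)) should come back to 3.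

- **Step 6.** Ozone may attack the two electron-rich arenes or the benzylic positions in competition with the terminal alkene, or over-oxidise. Fallback: from 10, osmium-catalysed dihydroxylation (OsO4 cat., NMO, acetone/H2O) should give 1-{(2R,3S,4R)-2-[4-(benzyloxy)-3-methoxyphenyl]-4-{(R)-[4-(benzyloxy)-3-methoxyphenyl](hydroxy)methyl}tetrahydrofuran-3-yl}ethane-1,2-diol F4 (epimer mixture at the new carbinol, which is immaterial). Glycol cleavage with NaIO4 (THF/H2O) should give aldehyde 11, and NaBH4 in MeOH at 0 °C should come back to 12.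

**Further compounds**
F1 | step 3 | (3S,4R,5R)-3-[4-(benzyloxy)-3-methoxybenzoyl]-5-[4-(benzyloxy)-3-methoxyphenyl]-4-vinyldihydrofuran-2(3H)-one | COc1cc(C(=O)[C@H]2C(=O)O[C@@H](c3ccc(OCc4ccccc4)c(OC)c3)[C@@H]2C=C)ccc1OCc1ccccc1
F2 | step 1 | racemic methyl 4-[4-(benzyloxy)-3-methoxyphenyl]-4-hydroxybut-2-ynoate | COC(=O)C#CC(O)c1ccc(OCc2ccccc2)c(OC)c1
F3 | step 1 | methyl 4-[4-(benzyloxy)-3-methoxyphenyl]-4-oxobut-2-ynoate | COC(=O)C#CC(=O)c1ccc(OCc2ccccc2)c(OC)c1
F4 | step 6 | 1-{(2R,3S,4R)-2-[4-(benzyloxy)-3-methoxyphenyl]-4-{(R)-[4-(benzyloxy)-3-methoxyphenyl](hydroxy)methyl}tetrahydrofuran-3-yl}ethane-1,2-diol (epimer mixture at the new carbinol) | COc1cc([C@H](O)[C@H]2CO[C@@H](c3ccc(OCc4ccccc4)c(OC)c3)[C@@H]2C(O)CO)ccc1OCc1ccccc1
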